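The target is what we want, so we first ask whether its fraction of the charge at the end depends on how much was charged. If every step is first order, the rate equations are linear. Scaling the charge then scales every amount, and the fractions stay put. That symmetric case is our zero. A step of another order can move a flask off it.

| flask | substrate | remark | time |
|---|---|---|---|
| birch | 0.24 M | run made earlier |  |
| alder | 0.67 M | run made earlier |  |
| maple | 1.6 M | run made earlier |  |
| blue | 0.30 M |  | 30 h |
| violet | 0.40 M |  | 30 h |
| grey | 0.60 M |  | 30 h |
| teal | 1.0 M |  | 30 h |
| ochre | 1.5 M |  | 30 h |

| run | time / h | target / % | substrate / % |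
|---|---|---|---|
| birch | 2.50 | 5.2 | 84.7 |
| birch | 6.00 | 7.8 | 67.3 |
| birch | 12.0 | 11.2 | 46.2 |
| birch | 30.0 | 15.3 | 15.0 |
| alder | 2.50 | 2.1 | 84.2 |
| alder | 6.00 | 6.9 | 69.8 |
| alder | 12.0 | 9.3 | 47.6 |
| alder | 30.0 | 16.2 | 15.4 |
| maple | 2.50 | 3.5 | 86.7 |
| maple | 6.00 | 7.3 | 67.0 |
| maple | 12.0 | 10.5 | 46.1 |
| maple | 30.0 | 16.0 | 14.2 |

(each reading ± 1 percentage point)

- "hardly changes" means that all values lie within two and a half points (for a concentration: within two and a half percent of the largest)

1. amount of target at the end, in percent of the substrate charged for blue, violet, grey, teal, ochre, in this order
2. how the row runs (hardly changes / falls all the way / rises, then falls / falls, then rises / rises all the way)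

Does the target leave that zero? At 30.0 h, birch with 0.24 M holds a target fraction of 15.3%, and maple with 1.6 M holds 16.0%. The logarithm of the target ratio over the logarithm of the charge ratio gives 0.0236. This is our charge exponent, which is zero in the symmetric case. It is a reading: the gap of 0.7 percentage points is smaller than the scatter of 1 point.

Does the substrate agree? Its fractions, 15.0% and 14.2%, give an exponent of −0.0289, and their gap of 0.8 points is also below the scatter.

What does the exponent do to the row? Blue's charge lies above birch's and ochre's below maple's, so the row stays inside the tested range. Taken at face value, the exponent makes ochre 1.04 times blue. On the mean target reading of birch, alder and maple at 30.0 h, 15.8%, that is 0.61 points, again below the scatter. We commit to a flat row at that mean.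

The forecast gives 15.8% at each point and calls the row hardly changes: “Every step therefore looks first order, and percent yield should not depend on concentration.”

The flask gives 15.6% at each point, and the row hardly changes.

    substrate → intermediate A (k = 0.0497 h⁻¹)
    intermediate A ⇌ intermediate B (K = 4.83, k = 0.00229 h⁻¹)
    substrate → target (k = 0.0141 h⁻¹)
    target → over-reaction product (k = 0.00972 h⁻¹)

In blue, the substrate fell to 14.7% by 30.0 h, and at the start it fed intermediate A 3.5 times as fast as target. Meanwhile target in blue went on to over-reaction product, with a half-life of 71 h by that step, yet at 30.0 h it was still made 1.37 times faster than used up, each step taken net. The charge exponent of the row from blue to ochre is 0. At 300 h, target stood at 1.41% in blue and 1.41% in ochre, an exponent of 0.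

(The readings stem from a simulated flask for an exercise.)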